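At the 40.0 h reading the two earlier runs have levelled off: since 25.0 h, cedar's substrate has gone from 48.5% to 48.6% and maple's from 63.5% to 62.5%.

| setting | maple | cedar | flask |
|---|---|---|---|
| substrate | 0.050 M (fed, over 3.0 h) | 0.050 M (fed, over 3.0 h) | 0.050 M (fed, over 3.0 h) |
| coupling partner | 0.024 M | 0.036 M | 0.0475 M |
| remark | run made earlier; the fed solution adds 0.50 times the starting volume | run made earlier; the fed solution adds 0.50 times the starting volume | the fed solution adds 0.50 times the starting volume |
| time |  |  | 40 h |

| run | time / h | substrate / % | mono adduct / % |
|---|---|---|---|
| maple | 3.00 | 88.7 | 9.3 |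
| maple | 5.00 | 81.2 | 16.1 |
| maple | 8.00 | 74.4 | 21.3 |
| maple | 12.0 | 67.5 | 24.6 |
| maple | 15.0 | 65.5 | 26.1 |
| maple | 25.0 | 63.5 | 27.8 |
| maple | 40.0 | 62.5 | 27.9 |
| cedar | 3.00 | 85.5 | 12.3 |
| cedar | 5.00 | 74.4 | 20.8 |
| cedar | 8.00 | 65.0 | 26.6 |
| cedar | 12.0 | 56.4 | 29.4 |
| cedar | 15.0 | 53.6 | 32.3 |
| cedar | 25.0 | 48.5 | 31.9 |
| cedar | 40.0 | 48.6 | 31.4 |

(each reading ± 0.5 percentage points)

- amounts and yields of released group count idle adduct too
- charges are per starting volume, the dose included; the dosed solution carries all of it
- the numbers in the tables scatter with a standard deviation of 0.5 percentage points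
- steps that have been proposed: substrate + coupling partner -> mono adduct + released group; coupling partner + mono adduct -> bis adduct + released group; coupling partner + released group <-> idle adduct; released group -> by-product carried off
- the earlier runs do not show how much of coupling partner is bound; that part of a forecast is a guess

- part of the substrate that has reacted at 40 h
- share of the unused coupling partner that is free and not bound as idle adduct, at 40 h

I count in percent of the substrate charged: E is the coupling partner charged, c the substrate reacted, m the mono adduct and b the bis adduct, taken as the rest of the reacted substrate. A mono adduct has taken one partner and a bis adduct two, so with the partner used up E = m + 2b. Since c = m + b, it follows that c = (E + m)/2.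

| run | E | m | (E + m)/2 | c read |
|---|---|---|---|---|
| maple | 48.0% | 27.9% | 37.9% | 37.5% |
| cedar | 72.0% | 31.4% | 51.7% | 51.4% |

In the maple row the last two columns differ by 0.45 percentage points, and in the cedar row by 0.3 points. That is about the scatter, so I take the partner in both runs as used up at that last reading. Reading down the columns, m climbs by 3.5 points, less than the 24 points that E climbs. So I freeze m at cedar's 31.4%, the frozen mono share. For the new flask, E = 95.0% then gives c = 63.2%. The runs do not show how much partner is bound, so I reckon no free share.

The forecast gives 63% reacted and 65% free, saying “I guess mostly free, with wide uncertainty”.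

The flask gives 63.6% reacted and 99.8% free.

    substrate + coupling partner → mono adduct + released group (k = 4.80 M⁻¹ h⁻¹)
    coupling partner + mono adduct → bis adduct + released group (k = 5.80 M⁻¹ h⁻¹)
    coupling partner + released group ⇌ idle adduct, settled at all times (K = 61.0 M⁻¹)
    released group → by-product carried off (k = 1.10 h⁻¹)

The coupling partner, the limiting reagent, ends the flask at 0.73% of its charge, less than the 36% of substrate left. In the flask mono adduct ends at 32.8%, which is 1.4 points above the 31.4% I froze from cedar's reading. The neighbouring flask holds 0.085 M of substrate, all else as before, so E = 55.9%, and the frozen share gives c = 43.6%. That neighbour ends with 42.8% of its substrate reacted, mono adduct at 29.6% and bis adduct at 13.1%.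

All runs stem from a simulated flask from invented constants; scatter was added.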